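How much of the violet flask's substrate stood as target at 8.7 h, and to what powers of substrate and free catalyst did the starting rate answer? I built the flask one process at a time from the runs so far.

| flask | substrate | free catalyst | time |
|---|---|---|---|
| green | 1.00 M | 0.00200 M |  |
| red | 0.600 M | 0.00200 M |  |
| teal | 0.500 M | 0.00200 M |  |
| ochre | 1.00 M | 0.00100 M |  |
| violet | 0.200 M | 0.00200 M | 8.7 h |

| green run: time / h | green run: [target] / M | red run: time / h | red run: [target] / M | teal run: time / h | teal run: [target] / M | ochre run: time / h | ochre run: [target] / M |
|---|---|---|---|---|---|---|---|
| 0.31 | 0.058 | 0.31 | 0.024 | 0.31 | 0.028 | 0.31 | 0.033 |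
| 0.95 | 0.146 | 0.95 | 0.084 | 0.95 | 0.072 | 0.95 | 0.100 |
| 1.8 | 0.251 | 1.8 | 0.160 | 1.8 | 0.132 | 1.8 | 0.180 |
| 2.9 | 0.356 | 2.9 | 0.218 | 2.9 | 0.185 | 2.9 | 0.257 |
| 4.1 | 0.437 | 4.1 | 0.276 | 4.1 | 0.225 | 4.1 | 0.327 |
| 5.5 | 0.504 | 5.5 | 0.315 | 5.5 | 0.268 | 5.5 | 0.389 |
| 7.0 | 0.554 | 7.0 | 0.345 | 7.0 | 0.293 | 7.0 | 0.442 |
| 8.7 | 0.577 | 8.7 | 0.361 | 8.7 | 0.308 | 8.7 | 0.475 |

(each reading ± 0.003 M)

- Overall: substrate -> target, with free catalyst as catalyst.
- Constant volume, constant temperature.
- An order is taken over about fifteen percent of the charge, up and down.

- the exponent of [free catalyst] in the starting rate at the charge of the green run (at the point where two percent of the substrate have become target)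
- the exponent of [substrate] in the starting rate at the charge of the green run (at the point where two percent of the substrate have become target) (one fixed amount of target, the same in the runs compared)
- target in the violet run at 8.7 h, as a share of the substrate charged

1. Main step. In the green run at 0.95 h the pace came to 0.166 h⁻¹, where by pace I mean minus the natural logarithm of the unturned share of substrate, divided by the time: the pseudo-first-order constant. The teal run, with half the substrate, gave 0.164 h⁻¹ at that time, so I put the substrate exponent at 1.02. With this step and the green pace, I reckoned 76.4% for the violet run at 8.7 h.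

2. Catalyst. The ochre run, with half the catalyst, gave a pace of 0.111 h⁻¹. The logarithm of the pace ratio over that of the charge ratio gave me an exponent of 0.583. The violet run carries the green catalyst charge, 0.00200 M, so its number stayed at 76.4%.

3. Losses. At 8.7 h the green run stood 19 percentage points below that figure and the teal run 15 points below it, a smaller gap at the smaller charge. I took the gap as a part independent of charge plus a part growing with it, and ran a straight line through these two runs down to the violet charge. That line gave me 63.9% for the violet run, 13 points below my first number.

4. Forecast. It gave a catalyst exponent of 0.67, a substrate exponent of 0.97, and 63.5% for the violet run. Its catalyst exponent, higher than mine, came from fits to the whole curves: “Doubling the catalyst therefore gives a factor of about 1.6”.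

5. Result. The simulation gave a catalyst exponent of 0.55, lower than the forecast's, a substrate exponent of 1.0, and 63.4% for the violet run.

    2 free catalyst ⇌ catalyst dimer, settled at all times (7530 L mol⁻¹)
    free catalyst + substrate → target + free catalyst (532.8 L mol⁻¹ h⁻¹)
    2 substrate → homo dimer (0.02934 L mol⁻¹ h⁻¹)
    target → decomposed product (0.03550 h⁻¹)

In the violet run, catalyst dimer stood in fast balance with free catalyst from the start to 8.7 h, and while free catalyst and substrate were there the main step made target. Alongside it, two substrate at a time went to homo dimer, and target, once made, went on to decomposed product with a rate constant of 0.0355 h⁻¹; the violet run ended at 63.4% of its charge, 13 points below the 76.4% reckoned from the green pace of 0.166 h⁻¹.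

The runs come from a simulation for substances that don't exist; noise was put on by code.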